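Watch the rate fall.

all flasks: catalyst 9.60 mM

| flask | starting material | partner | time |
|---|---|---|---|
| summer | 120 mM | 132 mM |  |
| dawn | 48.0 mM | 60.0 mM |  |
| dusk | 120 mM | 260 mM |  |
| winter | 300 mM | 132 mM | 30 min |

1. the power of [partner] that the first rate follows, about the charge of the summer run; measure it at two percent of starting material made into target
2. the power of [starting material] that the first rate follows, about the charge of the summer run; measure it at two percent of starting material made into target (one fixed amount of target, the same in the runs compared)
3. target in the winter run at 30 min, as a share of the starting material charged

- Overall: starting material + partner -> target, with catalyst as catalyst.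
- Constant volume, constant temperature.
- A reading of a species includes what of it is bound.
- "The second partner" is partner.
- An order is taken over about fifteen percent of the charge, up and down.

- summer run (time / min: [target] / mM): 1.2: 3.4; 2.7: 8.5; 6.0: 17.9; 13: 30.4; 30: 41.0
- dawn run (time / min: [target] / mM): 1.2: 1.2; 2.7: 4.4; 6.0: 9.3; 13: 17.6; 30: 25.8
- dusk run (time / min: [target] / mM): 1.2: 3.5; 2.7: 9.5; 6.0: 18.4; 13: 33.2; 30: 46.3

(readings scatter by 0.4 mM)

Read the summer column first. Target grows at 2.85 mM/min between 2.7 min and 6.0 min, but at 0.624 mM/min between 13 min and 30 min. Now write the balance of the smaller summer charge: c(starting material), bound forms counted, equals its charge minus target. That leaves 65.8 % at 30 min, while the rate keeps 21.9 %, so the rate falls further than this balance shows.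

Treat the fall as a decay. Take the time between the two interval midpoints and divide it by the logarithm of the rate ratio: this gives the fall time, 11.3 min. The same reading gives 15.3 min for dawn and 13.7 min for dusk.

Then divide each last reading by one minus exp(−t/fall time) to get the reach, the target a curve of that shape heads for: 44.1 mM in summer, 30.0 mM at dawn and 52.1 mM at dusk.

Across these runs, reach follows partner with power 0.247 and starting material with power 0.208. Winter charges the summer amount of partner, so I take the summer fall time for it. Its reach is then 53.3 mM, and I reckon 49.6 mM at 30 min, or 16.5 %. Partner is the limiting reagent there, with 132 mM against 300 mM, which caps target at 44.0 % of the starting material.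

The first interval gives me rough powers of 0.240 for partner and 0.302 for starting material, taken over the wide steps between runs. The forecast gives 0.3 for partner, 0.22 for starting material and 16 % for winter, and holds that the “catalyst is dying with time”; my rough starting material power is higher than its 0.22.

Winter gives 15.8 %, which is 47.4 mM of target. About the summer charge, the first rate follows partner with power 0.25 and starting material with power 0.42, the second higher than the forecast's 0.22. catalyst + starting material → catalyst-substrate complex (31.14 /M/min); catalyst-substrate complex + partner → target + catalyst (18.42 /M/min); 2 partner → lost reagent (1.308 /M/min); 2 starting material ⇌ idle substrate dimer, settled at all times (172.0 /M)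

The summer fall time turns the winter result into a reach of 51.0 mM. At dawn, the fall time and reach put a quarter of the charge at 7.79 min, and the flask reaches it at 7.68 min.

The earlier runs and the new flask come from a simulation with made-up constants; noise was put on by code.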